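**Retrosynthetic overview**

1. The route rests on C4a: a tertiary carbinol wedged between the fully substituted C5 and C8a, trans-diaxial to the C5 hydroxyl and γ to the C2=O/C3=C4 enone. The diol is read as the hydrate of the C4a–C5 epoxide of a 2-keto-3,4a(5)-dienone, so no nucleophile ever has to add to a C4a ketone.
2. Diol ⇒ α-epoxide ⇒ dienone 26. Ring A (C1–C2–C3–C4–C4a–C8a) ⇒ C3=C4 by intramolecular aldol condensation of keto-enal 24, the C3 methylene of the C2 ketone adding to the C4 aldehyde.
3. 24 ⇒ C2–C3 bond from ring B aldehyde 8 and the cyclopentylmethyl metal made from iodide 18. The C4 aldehyde comes from the enol triflate by carbonylative lactonisation, reduction and double oxidation.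
4. 8 comes from 2-methylcyclohexane-1,3-dione (C8a by desymmetrising reduction, C8–Br by inversion); 18 comes from camphanic acid (C3'–Br by reagent-controlled reduction, then inversion).
5. Ring order: ring B and the cyclopentane are carried from the starting materials, ring A is closed in step 17 through the enol under acid, and the epoxide and diol follow.

Key step: step 17

Remark on the chemistry: (1R,4S)-camphanic acid, the lactone acid of (1S,3R)-camphoric acid, is taken as a commercial starting material. The carbinol centre made in step 13 is carried as an epimer mixture because step 16 oxidises it. Decalin atoms are numbered as in the target (C2 ketone, C3 cyclopentyl-bearing, C4a and C5 carbinols, C8 CHBr, C8a C–Me); cyclopentane atoms are primed.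

**Route**

Step 1
Reactants: 1 2-methylcyclohexane-1,3-dione; 2 allyl bromide
Product: 3 2-allyl-2-methylcyclohexane-1,3-dione
Conditions: 1 M NaOH (aq), rt
Reagents that add atoms: none
Why: C-Alkylation of the 1,3-dione enolate by the allylic bromide in water, where solvation of the enolate oxygens favours attack through carbon, builds the quaternary carbon that becomes C8a.

Step 2
Reactants: 3 2-allyl-2-methylcyclohexane-1,3-dione
Product: 4 (2R,3R)-2-allyl-3-hydroxy-2-methylcyclohexan-1-one (OH cis to allyl)
Conditions: (S)-Me-CBS [(3aS)-1-methyl-3,3-diphenyltetrahydro-1H,3H-pyrrolo[1,2-c][1,3,2]oxazaborole] (0.2 equiv), catecholborane (1.1 equiv), toluene, −78 °C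
Reagents that add atoms: none
Why: Corey–Bakshi–Shibata reduction desymmetrises the prochiral dione: the catalyst (quaternary carbon as the large group) is expected to give the R carbinol, and hydride delivery past the methyl rather than the allyl group then fixes the quaternary centre as R with OH cis to allyl, the other diastereomer being removed by chromatography if it forms.

Step 3
Reactants: 4 (2R,3R)-2-allyl-3-hydroxy-2-methylcyclohexan-1-one
Product: 5 (2S,3S)-2-allyl-3-bromo-2-methylcyclohexan-1-one (Br cis to methyl)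
Conditions: CBr4, PPh3, 2,6-lutidine, toluene, 0 to 60 °C
Reagents that add atoms: carbon tetrabromide, BrC(Br)(Br)Br
Why: Appel reaction in which bromide displaces the oxyphosphonium by SN2 with inversion, placing bromine cis to the methyl group (the C8/C8a relation of the target), while the carbonyl on the quaternary carbon disfavours ionisation and alkyl shift.

Step 4
Reactants: 5 (2S,3S)-2-allyl-3-bromo-2-methylcyclohexan-1-one
Product: 6 (2S,3S)-2-allyl-3-bromo-2,6-dimethylcyclohexan-1-one (C6 epimers)
Conditions: LiN(i-Pr)2, THF, −78 °C; MeI, −78 to −20 °C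
Reagents that add atoms: iodomethane, CI
Why: Kinetic enolate alkylation, in which the ketone can enolise only towards C6 because C2 is quaternary, and the new centre is of no consequence since it becomes sp2 in step 5.

Step 5
Reactants: 6 (2S,3S)-2-allyl-3-bromo-2,6-dimethylcyclohexan-1-one
Product: 7 (5S,6S)-6-allyl-5-bromo-2,6-dimethylcyclohex-1-en-1-yl trifluoromethanesulfonate
Conditions: KN(SiMe3)2, THF, −78 °C; PhNTf2, −78 to 0 °C
Reagents that add atoms: N-phenylbis(trifluoromethanesulfonimide), O=S(=O)(N(c1ccccc1)S(=O)(=O)C(F)(F)F)C(F)(F)F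
Why: Enolate O-sulfonylation, in which deprotonation is possible only at the methyl-bearing carbon, so the tetrasubstituted enol triflate forms as one regioisomer, as is usual for 2,2,6-trisubstituted cyclohexanones.

Step 6
Reactants: 7 (5S,6S)-6-allyl-5-bromo-2,6-dimethylcyclohex-1-en-1-yl trifluoromethanesulfonate
Product: 8 (5S,6S)-5-bromo-2,6-dimethyl-6-(2-oxoethyl)cyclohex-1-en-1-yl trifluoromethanesulfonate
Conditions: OsO4 (cat.), NaIO4, 2,6-lutidine, dioxane–H2O, rt
Reagents that add atoms: osmium tetroxide, O=[Os](=O)(=O)=O; sodium periodate, [Na+].[O-]I(=O)(=O)=O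
Why: Lemieux–Johnson cleavage, in which OsO4 dihydroxylates the monosubstituted alkene and leaves the electron-poor tetrasubstituted enol triflate alone, and periodate cleaves the diol to the aldehyde that becomes C2.

Step 7
Reactants: 9 (1R,4S)-camphanic acid
Product: 12 (1S)-1,2,2-trimethyl-3-oxocyclopentane-1-carboxylic acid, via camphanoyl azide 10 (not isolated), via bridgehead isocyanate 11 (not isolated)
Conditions: (PhO)2P(O)N3, Et3N, toluene, rt then 90 °C; then 2 M HCl, dioxane, 80 °C
Reagents that add atoms: water, O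
Why: Curtius rearrangement (retention at the bridgehead) turns the α-acyloxy acid into an α-acyloxy isocyanate, whose hydrolysis gives a hemiaminal ester that collapses to the C3' ketone and frees the C1' carboxylic acid, leaving the quaternary stereocentre untouched.

Step 8
Reactants: 12 (1S)-1,2,2-trimethyl-3-oxocyclopentane-1-carboxylic acid
Product: 13 methyl (1S)-1,2,2-trimethyl-3-oxocyclopentane-1-carboxylate
Conditions: MeI, K2CO3, DMF, rt
Reagents that add atoms: iodomethane, CI
Why: Carboxylate O-alkylation (SN2 on iodomethane) esterifies the hindered tertiary acid without touching the ketone.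

Step 9
Reactants: 13 methyl (1S)-1,2,2-trimethyl-3-oxocyclopentane-1-carboxylate
Product: 14 methyl (1S,3S)-3-hydroxy-1,2,2-trimethylcyclopentane-1-carboxylate (OH trans to the ester)
Conditions: (R)-Me-CBS [(3aR)-1-methyl-3,3-diphenyltetrahydro-1H,3H-pyrrolo[1,2-c][1,3,2]oxazaborole] (0.2 equiv), BH3·SMe2, THF, −20 °C
Reagents that add atoms: none
Why: Corey–Bakshi–Shibata reduction under reagent control (gem-dimethyl carbon large, CH2 small) is expected to give the S carbinol, with OH cis to the C1' methyl and trans to the ester, overriding the weak bias of the remote quaternary centre, and any cis epimer would lactonise and separate.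

Step 10
Reactants: 14 methyl (1S,3S)-3-hydroxy-1,2,2-trimethylcyclopentane-1-carboxylate
Product: 15 (1S,3S)-3-(hydroxymethyl)-2,2,3-trimethylcyclopentan-1-ol
Conditions: LiAlH4, THF, 0 °C to reflux
Reagents that add atoms: none
Why: Hydride reduction of the ester to the primary alcohol, with no stereocentre affected.

Step 11
Reactants: 15 (1S,3S)-3-(hydroxymethyl)-2,2,3-trimethylcyclopentan-1-ol
Product: 17 (1S,3S)-3-(iodomethyl)-2,2,3-trimethylcyclopentan-1-ol, via primary triflate 16 (not isolated)
Conditions: Tf2O (1.05 equiv), 2,6-lutidine, CH2Cl2, −78 °C; then Bu4NI, −78 °C to rt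
Reagents that add atoms: tetrabutylammonium iodide, CCCC[N+](CCCC)(CCCC)CCCC.[I-]
Why: Selective O-triflation of the primary hydroxyl at low temperature followed by SN2 displacement with iodide gives the neopentyl-type iodide, and the trans secondary hydroxyl cannot reach the activated carbon, so no cyclic ether can form.

Step 12
Reactants: 17 (1S,3S)-3-(iodomethyl)-2,2,3-trimethylcyclopentan-1-ol
Product: 18 (1S,3R)-3-bromo-1-(iodomethyl)-1,2,2-trimethylcyclopentane (Br cis to CH2I)
Conditions: CBr4, PPh3, 2,6-lutidine, toluene, 70 °C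
Reagents that add atoms: carbon tetrabromide, BrC(Br)(Br)Br
Why: Appel reaction with inversion at C3' (SN2 by bromide on the oxyphosphonium) turns the S carbinol into the R bromide cis to the iodomethyl group, the neopentyl primary iodide being inert to these conditions.

Step 13
Reactants: 8 (5S,6S)-5-bromo-2,6-dimethyl-6-(2-oxoethyl)cyclohex-1-en-1-yl trifluoromethanesulfonate; 18 (1S,3R)-3-bromo-1-(iodomethyl)-1,2,2-trimethylcyclopentane
Product: 21 (5S,6S)-5-bromo-6-{3-[(1R,3R)-3-bromo-1,2,2-trimethylcyclopentyl]-2-hydroxypropyl}-2,6-dimethylcyclohex-1-en-1-yl trifluoromethanesulfonate (carbinol epimers), via organolithium 19 (not isolated), via organocerium 20 (not isolated)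
Conditions: 18, t-BuLi (2.05 equiv), Et2O–pentane, −78 °C; CeCl3, THF, −78 °C; then 8, −78 °C; aq. NH4Cl
Reagents that add atoms: none
Why: Lithium–iodine exchange (much faster at the primary iodide than at the secondary bromide at −78 °C), transmetalation to the less basic organocerium and 1,2-addition to the aldehyde form the C2–C3 bond, the new carbinol being an epimer mixture that step 16 removes.

Step 14
Reactants: 21 hydroxy triflate
Product: 22 (4aS,5S)-5-bromo-3-{[(1R,3R)-3-bromo-1,2,2-trimethylcyclopentyl]methyl}-4a,8-dimethyl-3,4,4a,5,6,7-hexahydro-1H-isochromen-1-one (C3 epimers; δ-lactone joining the C4 carbonyl to the C2 oxygen)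
Conditions: Pd(OAc)2 (10 mol %), 1,3-bis(diphenylphosphino)propane, CO (1 atm), Et3N, DMF, 60 °C
Reagents that add atoms: carbon monoxide, [C-]#[O+]
Why: Palladium-catalysed carbonylation of the enol triflate, in which oxidative addition, CO insertion and intramolecular capture of the acylpalladium by the C2 hydroxyl (six-membered ring) install C4 as a lactone carbonyl, while the secondary alkyl bromides do not add to palladium with this ligand.

Step 15
Reactants: 22 unsaturated δ-lactone
Product: 23 1-[(1S,2S)-2-bromo-6-(hydroxymethyl)-1,5-dimethylcyclohex-5-en-1-yl]-3-[(1R,3R)-3-bromo-1,2,2-trimethylcyclopentyl]propan-2-ol (carbinol epimers)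
Conditions: i-Bu2AlH (4 equiv), CH2Cl2, −78 to 0 °C; aq. potassium sodium tartrate
Reagents that add atoms: none
Why: i-Bu2AlH reduces the unsaturated lactone in the 1,2-sense through the lactol to the ene-diol and does not reduce alkyl bromides.

Step 16
Reactants: 23 ene-diol
Product: 24 (5S,6S)-5-bromo-6-{3-[(1R,3R)-3-bromo-1,2,2-trimethylcyclopentyl]-2-oxopropyl}-2,6-dimethylcyclohex-1-ene-1-carbaldehyde
Conditions: (COCl)2, DMSO, CH2Cl2, −78 °C; Et3N, −78 to 0 °C
Reagents that add atoms: none
Why: Swern oxidation activates both hydroxyls before base is added, so the allylic primary alcohol gives the enal and the secondary alcohol the ketone without passing through a lactol that would re-form the lactone.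

Step 17
Reactants: 24 keto-enal
Product: 26 (8S,8aS)-8-bromo-3-[(1R,3R)-3-bromo-1,2,2-trimethylcyclopentyl]-5,8a-dimethyl-6,7,8,8a-tetrahydronaphthalen-2(1H)-one, via aldol 25 (not isolated)
Conditions: TsOH·H2O (0.2 equiv), benzene, reflux, Dean–Stark
Reagents that add atoms: none
Why: Acid-catalysed enolisation of the C2 ketone towards C3, addition of the enol to the protonated C4 aldehyde and loss of water from the doubly allylic aldol 25 give the linearly conjugated dienone, with removal of water driving the sequence. The closest known reaction type is the acid-catalysed intramolecular aldol condensation of 1,5-keto-aldehydes to cyclohexenones, and hindered enals of the 2,6,6-trisubstituted cyclohexenecarbaldehyde type are known to condense with ketones. Ring A closes in the 6-(enolexo)-exo-trig mode. No stereocentre is formed in the product, and C8, C8a and the cyclopentane centres carry no acidic hydrogen, so nothing is scrambled. The step needs C3 rather than C1 as nucleophile and 1,2- rather than 1,4-addition to the enal: closure from C1 would give a four-membered ring and reverts, and 1,4-addition of C3 would have to build a quaternary C5 inside a bridged bicycle. The enol (acid) mode is chosen over an enolate because an enolate at C1 is γ to the C8 bromide and could close a cyclopropane and because base could eliminate HBr; γ-enolisation of the enal is reversible and returns the conjugated aldehyde.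

Step 18
Reactants: 26 dienone
Product: 27 (4aR,5S,8S,8aS)-8-bromo-3-[(1R,3R)-3-bromo-1,2,2-trimethylcyclopentyl]-4a,5-epoxy-5,8a-dimethyl-4a,5,6,7,8,8a-hexahydronaphthalen-2(1H)-one
Conditions: dimethyldioxirane, acetone, 0 °C
Reagents that add atoms: dimethyldioxirane, CC1(C)OO1
Why: Electrophilic epoxidation takes the electron-richer tetrasubstituted γ,δ-alkene C4a=C5 rather than the enone alkene C3=C4, and attack anti to the axial C8a methyl should set the epoxide oxygen α at C4a (R) and C5 (S).

Step 19
Reactants: 27 α-epoxide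
Product: 28 (4aR,5R,8S,8aS)-8-bromo-3-[(1R,3R)-3-bromo-1,2,2-trimethylcyclopentyl]-4a,5-dihydroxy-5,8a-dimethyl-4a,5,6,7,8,8a-hexahydronaphthalen-2(1H)-one
Conditions: HClO4 (cat.), THF–H2O, 0 °C to rt
Reagents that add atoms: water, O
Why: Acid-catalysed epoxide hydrolysis in the trans-diaxial (Fürst–Plattner) sense, in which water opens the tertiary C5 with inversion because positive charge at C4a would be γ to the enone carbonyl and its rear face is shut by the ring fusion, leaving the C4a oxygen α and placing the C5 hydroxyl β.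

**Compound list**

1 | 2-methylcyclohexane-1,3-dione | CC1C(=O)CCCC1=O | starting material
2 | allyl bromide | C=CCBr | starting material
3 | 2-allyl-2-methylcyclohexane-1,3-dione | C=CCC1(C)C(=O)CCCC1=O | intermediate
4 | (2R,3R)-2-allyl-3-hydroxy-2-methylcyclohexan-1-one | C=CC[C@]1(C)[C@H](O)CCCC1=O | intermediate
5 | (2S,3S)-2-allyl-3-bromo-2-methylcyclohexan-1-one | C=CC[C@]1(C)[C@@H](Br)CCCC1=O | intermediate
6 | (2S,3S)-2-allyl-3-bromo-2,6-dimethylcyclohexan-1-one (C6 epimers) | C=CC[C@]1(C)[C@@H](Br)CCC(C)C1=O | intermediate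
7 | (5S,6S)-6-allyl-5-bromo-2,6-dimethylcyclohex-1-en-1-yl trifluoromethanesulfonate | C=CC[C@]1(C)[C@@H](Br)CCC(C)=C1OS(=O)(=O)C(F)(F)F | intermediate
8 | (5S,6S)-5-bromo-2,6-dimethyl-6-(2-oxoethyl)cyclohex-1-en-1-yl trifluoromethanesulfonate | O=CC[C@]1(C)[C@@H](Br)CCC(C)=C1OS(=O)(=O)C(F)(F)F | intermediate
9 | (1R,4S)-camphanic acid [(1R,4S)-4,7,7-trimethyl-3-oxo-2-oxabicyclo[2.2.1]heptane-1-carboxylic acid] | CC1(C)[C@@]2(C(=O)O)CC[C@]1(C)C(=O)O2 | starting material
10 | (1R,4S)-camphanoyl azide | CC1(C)[C@@]2(C(=O)N=[N+]=[N-])CC[C@]1(C)C(=O)O2 | intermediate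
11 | (1R,4S)-1-isocyanato-4,7,7-trimethyl-2-oxabicyclo[2.2.1]heptan-3-one | CC1(C)[C@@]2(N=C=O)CC[C@]1(C)C(=O)O2 | intermediate
12 | (1S)-1,2,2-trimethyl-3-oxocyclopentane-1-carboxylic acid | CC1(C)C(=O)CC[C@]1(C)C(=O)O | intermediate
13 | methyl (1S)-1,2,2-trimethyl-3-oxocyclopentane-1-carboxylate | CC1(C)C(=O)CC[C@]1(C)C(=O)OC | intermediate
14 | methyl (1S,3S)-3-hydroxy-1,2,2-trimethylcyclopentane-1-carboxylate | CC1(C)[C@@H](O)CC[C@]1(C)C(=O)OC | intermediate
15 | (1S,3S)-3-(hydroxymethyl)-2,2,3-trimethylcyclopentan-1-ol | CC1(C)[C@@H](O)CC[C@]1(C)CO | intermediate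
16 | [(1S,3S)-3-hydroxy-1,2,2-trimethylcyclopentyl]methyl trifluoromethanesulfonate | CC1(C)[C@@H](O)CC[C@]1(C)COS(=O)(=O)C(F)(F)F | intermediate
17 | (1S,3S)-3-(iodomethyl)-2,2,3-trimethylcyclopentan-1-ol | CC1(C)[C@@H](O)CC[C@]1(C)CI | intermediate
18 | (1S,3R)-3-bromo-1-(iodomethyl)-1,2,2-trimethylcyclopentane | CC1(C)[C@H](Br)CC[C@]1(C)CI | intermediate
19 | [(3-bromo-1,2,2-trimethylcyclopentyl)methyl]lithium, configuration as in 18 | CC1(C)[C@H](Br)CC[C@]1(C)C[Li] | intermediate
20 | [(3-bromo-1,2,2-trimethylcyclopentyl)methyl]cerium dichloride, configuration as in 18 | CC1(C)[C@H](Br)CC[C@]1(C)C[Ce](Cl)Cl | intermediate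
21 | (5S,6S)-5-bromo-6-{3-[(1R,3R)-3-bromo-1,2,2-trimethylcyclopentyl]-2-hydroxypropyl}-2,6-dimethylcyclohex-1-en-1-yl trifluoromethanesulfonate (carbinol epimers) | CC1(C)[C@H](Br)CC[C@]1(C)CC(O)C[C@]1(C)[C@@H](Br)CCC(C)=C1OS(=O)(=O)C(F)(F)F | intermediate
22 | (4aS,5S)-5-bromo-3-{[(1R,3R)-3-bromo-1,2,2-trimethylcyclopentyl]methyl}-4a,8-dimethyl-3,4,4a,5,6,7-hexahydro-1H-isochromen-1-one (C3 epimers) | CC1(C)[C@H](Br)CC[C@]1(C)CC1C[C@]2(C)[C@@H](Br)CCC(C)=C2C(=O)O1 | intermediate
23 | 1-[(1S,2S)-2-bromo-6-(hydroxymethyl)-1,5-dimethylcyclohex-5-en-1-yl]-3-[(1R,3R)-3-bromo-1,2,2-trimethylcyclopentyl]propan-2-ol (carbinol epimers) | CC1(C)[C@H](Br)CC[C@]1(C)CC(O)C[C@]1(C)[C@@H](Br)CCC(C)=C1CO | intermediate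
24 | (5S,6S)-5-bromo-6-{3-[(1R,3R)-3-bromo-1,2,2-trimethylcyclopentyl]-2-oxopropyl}-2,6-dimethylcyclohex-1-ene-1-carbaldehyde | CC1(C)[C@H](Br)CC[C@]1(C)CC(=O)C[C@]1(C)[C@@H](Br)CCC(C)=C1C=O | intermediate
25 | (8S,8aS)-8-bromo-3-[(1R,3R)-3-bromo-1,2,2-trimethylcyclopentyl]-4-hydroxy-5,8a-dimethyl-3,4,6,7,8,8a-hexahydronaphthalen-2(1H)-one (C3 and C4 epimers) | CC1(C)[C@H](Br)CC[C@]1(C)C1C(O)C2=C(C)CC[C@H](Br)[C@@]2(C)CC1=O | intermediate
26 | (8S,8aS)-8-bromo-3-[(1R,3R)-3-bromo-1,2,2-trimethylcyclopentyl]-5,8a-dimethyl-6,7,8,8a-tetrahydronaphthalen-2(1H)-one | CC1(C)[C@H](Br)CC[C@]1(C)C1=CC2=C(C)CC[C@H](Br)[C@@]2(C)CC1=O | intermediate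
27 | (4aR,5S,8S,8aS)-8-bromo-3-[(1R,3R)-3-bromo-1,2,2-trimethylcyclopentyl]-4a,5-epoxy-5,8a-dimethyl-4a,5,6,7,8,8a-hexahydronaphthalen-2(1H)-one | CC1(C)[C@H](Br)CC[C@]1(C)C1=C[C@@]23O[C@@]3(C)CC[C@H](Br)[C@@]2(C)CC1=O | intermediate
28 | (4aR,5R,8S,8aS)-8-bromo-3-[(1R,3R)-3-bromo-1,2,2-trimethylcyclopentyl]-4a,5-dihydroxy-5,8a-dimethyl-4a,5,6,7,8,8a-hexahydronaphthalen-2(1H)-one | CC1(C)[C@H](Br)CC[C@]1(C)C1=C[C@]2(O)[C@](C)(O)CC[C@H](Br)[C@@]2(C)CC1=O | target

**Step count**

Total: 19 steps. Longest linear sequence: 13 steps (steps 1–6 then 13–19; the cyclopentane branch, steps 7–12 then 13–19, is equally long).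

**Steps most likely to fail**

Step 12 (bromide at C3' by inversion). Substitution at a carbon flanked by the gem-dimethyl carbon may be outrun by methyl migration and elimination, and bromide has to enter on the face that carries the iodomethyl group. The fallback moves the substitution to a substrate whose flanking group is a small, non-participating, electron-withdrawing nitrile. It sets out from 12 and returns at 18. Acid 12 is converted with (COCl)2 and then NH3 into the keto amide F1, and (CF3CO)2O/pyridine dehydrates it to the keto nitrile F2. (R)-Me-CBS with catecholborane gives the trans hydroxy nitrile F3, and CBr4/PPh3 then gives the bromo nitrile F4 with bromine cis to the nitrile. i-Bu2AlH followed by aqueous HCl gives the aldehyde F5, NaBH4 gives the primary alcohol F6, and Tf2O/2,6-lutidine followed by Bu4NI gives 18.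

Step 13 (fragment union). The lithium–iodine exchange may not stay selective beside the secondary bromide (exchange or electron transfer at C–Br), and the hindered organometallic may deprotonate the aldehyde instead of adding. The fallback removes the bromide from the organometallic step and installs it after the lactone has tied up the C2 oxygen. It sets out from 17 and returns at 22. Alcohol 17 is silylated (t-BuMe2SiOTf, 2,6-lutidine) to the silyl ether iodide F7. Exchange with t-BuLi, transmetalation with CeCl3 and addition to 8 give the hydroxy triflate F8. Carbonylative lactonisation as in step 14 gives the lactone silyl ether F9, Bu4NF gives the hydroxy lactone F10, and CBr4/PPh3 with inversion gives 22.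

Step 17 (ring A closure). The closure may stall because both the enol carbon and the enal are hindered, leaving time for acid-promoted side reactions of the enal, or the alternative enol(ate) at C1 may divert material. The fallback adds a phosphonate at C3 so that only this carbon is deprotonated by a mild base and the C3=C4 bond forms by an intramolecular Horner–Wadsworth–Emmons reaction. It sets out from 18 and 8 and returns at 26. The lithium reagent from 18 is quenched with ClP(O)(OMe)2 to the phosphonate F11. Deprotonation with LiN(i-Pr)2 and addition to 8 give the hydroxy phosphonate triflate F12. The sequence of steps 14–16 then gives the lactone F13, the diol F14 and the keto phosphonate enal F15. LiCl/DBU in MeCN closes ring A to 26.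

**Further compounds**

F1 | step 12 | (1S)-1,2,2-trimethyl-3-oxocyclopentane-1-carboxamide | CC1(C)C(=O)CC[C@]1(C)C(N)=O
F2 | step 12 | (1S)-1,2,2-trimethyl-3-oxocyclopentane-1-carbonitrile | CC1(C)C(=O)CC[C@]1(C)C#N
F3 | step 12 | (1S,3S)-3-hydroxy-1,2,2-trimethylcyclopentane-1-carbonitrile | CC1(C)[C@@H](O)CC[C@]1(C)C#N
F4 | step 12 | (1S,3R)-3-bromo-1,2,2-trimethylcyclopentane-1-carbonitrile | CC1(C)[C@H](Br)CC[C@]1(C)C#N
F5 | step 12 | (1S,3R)-3-bromo-1,2,2-trimethylcyclopentane-1-carbaldehyde | CC1(C)[C@H](Br)CC[C@]1(C)C=O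
F6 | step 12 | [(1S,3R)-3-bromo-1,2,2-trimethylcyclopentyl]methanol | CC1(C)[C@H](Br)CC[C@]1(C)CO
F7 | step 13 | tert-butyl{[(1S,3S)-3-(iodomethyl)-2,2,3-trimethylcyclopentyl]oxy}dimethylsilane | CC1(C)[C@@H](O[Si](C)(C)C(C)(C)C)CC[C@]1(C)CI
F8 | step 13 | silyl ether analogue of 21 (OSiMe2t-Bu at C3' in place of Br, carbinol epimers) | CC1(C)[C@@H](O[Si](C)(C)C(C)(C)C)CC[C@]1(C)CC(O)C[C@]1(C)[C@@H](Br)CCC(C)=C1OS(=O)(=O)C(F)(F)F
F9 | step 13 | silyl ether analogue of 22 (OSiMe2t-Bu at C3' in place of Br) | CC1(C)[C@@H](O[Si](C)(C)C(C)(C)C)CC[C@]1(C)CC1C[C@]2(C)[C@@H](Br)CCC(C)=C2C(=O)O1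
F10 | step 13 | hydroxy lactone (free trans OH at C3' in place of Br in 22) | CC1(C)[C@@H](O)CC[C@]1(C)CC1C[C@]2(C)[C@@H](Br)CCC(C)=C2C(=O)O1
F11 | step 17 | dimethyl {[(1S,3R)-3-bromo-1,2,2-trimethylcyclopentyl]methyl}phosphonate | CC1(C)[C@H](Br)CC[C@]1(C)CP(=O)(OC)OC
F12 | step 17 | C3-dimethoxyphosphoryl analogue of 21 | CC1(C)[C@H](Br)CC[C@]1(C)C(P(=O)(OC)OC)C(O)C[C@]1(C)[C@@H](Br)CCC(C)=C1OS(=O)(=O)C(F)(F)F
F13 | step 17 | C3-dimethoxyphosphoryl analogue of 22 | CC1(C)[C@H](Br)CC[C@]1(C)C(P(=O)(OC)OC)C1C[C@]2(C)[C@@H](Br)CCC(C)=C2C(=O)O1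
F14 | step 17 | C3-dimethoxyphosphoryl analogue of 23 | CC1(C)[C@H](Br)CC[C@]1(C)C(P(=O)(OC)OC)C(O)C[C@]1(C)[C@@H](Br)CCC(C)=C1CO
F15 | step 17 | C3-dimethoxyphosphoryl analogue of 24 | CC1(C)[C@H](Br)CC[C@]1(C)C(P(=O)(OC)OC)C(=O)C[C@]1(C)[C@@H](Br)CCC(C)=C1C=O
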